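Compare two stretches of the alpha run. Doubling the time from 0.250 min to 0.500 min gave 8.5 percentage points of product, and from 0.500 min to 3.00 min each doubling still gave about as much on average, 8.3 points.

the same everywhere: substrate 0.50 M
- eta: free catalyst 0.018 mol%; temperature 55 °C; run made earlier
- alpha: free catalyst 0.33 mol%; temperature 66 °C; run made earlier
- spring: free catalyst 0.1 mol%; temperature 60 °C; time 4.0 min
- noon: free catalyst 0.4 mol%; temperature 60 °C; time 4.0 min
- midnight: free catalyst 0.06 mol%; temperature 60 °C; time 4.0 min
- autumn: free catalyst 0.03 mol%; temperature 60 °C; time 4.0 min
- summer: free catalyst 0.3 mol%; temperature 60 °C; time 4.0 min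

| eta: time / min | eta: product / % | alpha: time / min | alpha: product / % |
|---|---|---|---|
| 0.667 | 2.2 | 0.250 | 15.0 |
| 1.33 | 3.2 | 0.500 | 23.5 |
| 2.00 | 5.3 | 1.33 | 35.6 |
| 3.00 | 7.6 | 3.00 | 44.9 |

(scatter of a reading: 0.3 percentage points)



- ranking by amount of product, in percent of the substrate charged, from high to low, at 4.0 min (spring / noon / midnight / autumn / summer)
- the same order at 15 min (spring / noon / midnight / autumn / summer)
- the amount of product, in percent of the substrate charged of the flask you put first, at 4.0 min
- the amount of product, in percent of the substrate charged of the flask you put last, at 4.0 min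

Two chemists read this differently. The first sees a ceiling: alpha is closing on an equilibrium a little above its last reading of 44.9%, loading sets the speed of approach, and noon should stand near that reading at 15 min.

The second sees catalyst dying two at a time, a second-order deactivation. A flask with more catalyst then loses it sooner, so the clock that counts is the dose, loading times time. He carries one number, read from alpha's later stretch as 8.3 points: the doubling step, the product gained per doubling of dose.

I side with him and reckon from alpha's last reading, leaving aside that alpha ran hotter. Noon has 1.62 times that dose, which gives 50.6%. Autumn has 0.121 times it, which gives 19.7%. At 15 min noon should reach 66.4%, well past any ceiling near alpha's last reading.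

The forecast gives noon > summer > spring > midnight > autumn at 4.0 min and noon > summer > spring > midnight > autumn at 15 min, with 47% for noon and 17% for autumn against my 50.6% and 19.7%, and holds that “Neither explanation reverses the ranking”.

The simulation gives noon > summer > spring > midnight > autumn at 4.0 min, with noon at 49.2% and autumn at 16.7%. At 15 min the order is noon > summer > spring > midnight > autumn, with noon at 59.3%. Noon has passed alpha's last reading, so noon met no ceiling at that level, though my 66.4% overran it.

    substrate + free catalyst ⇌ catalyst intermediate (K = 2.70 L mol⁻¹, k = 11.0 L mol⁻¹ s⁻¹, Ea = 37.0 kJ mol⁻¹, ΔH = −41.0 kJ mol⁻¹)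
    2 free catalyst → spent catalyst (k = 15.0 L mol⁻¹ s⁻¹, Ea = 36.0 kJ mol⁻¹)
    catalyst intermediate ⇌ free catalyst + product (K = 0.830 M, k = 17.0 s⁻¹, Ea = 82.0 kJ mol⁻¹, ΔH = −3.00 kJ mol⁻¹)
    (constants at 60 °C)

Noon shows why. At 4.00 min it holds 88.8% of its catalyst as spent catalyst, and without that loss it stands at 68.3% instead of 49.2%. That loss is one part of the shortfall, and taking it away turns the order at 15 min, acting together with the reading time. The first chemist keeps the late region: from 15 min to 40.0 min, with 98.7% spent by the end, noon gains 4.2 points, less than the step predicts.

Autumn repeated at 45 °C has autumn's dose, so the step by itself predicts no change from 16.7%. That flask gives 9.15%, lower by 0.910 of a step, so the cold acted like cutting the dose to 0.532 of itself.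

The runs come from a simulation with made-up constants.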